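**Plan**

1. Numbering: labdane C1–C20 for the decalin and chain (C18 = 4α-CH2OH, C19 = 4β-CH3, C14 = vinylic CH); O1′, C2′–C5′ for the butenolide ring and C6′ for its exocyclic CH.
2. Cuts, in order: C14–C6′ together with the lactone bond O1′–C5′ (giving an E-iodoalkene triol and (Z)-3-methylpent-2-en-4-ynoic acid); then C13–C16 and C14–I (terminal alkyne); then O–C18 and O–C8 (back to C18–H and C8=C17); last, the alkyne back to the methyl ketone left when C14/C15 of (+)-larixol are excised.
3. Enabling feature: the Z enol-lactone unit O1′–C5′=C6′ of the butenolide ring is the anti adduct of the C2′ carboxyl across a C5′≡C6′ triple bond held cis by C3′=C4′. C6′ can therefore arrive as an sp carbon, couple to sp2 C14, and the ring closes 5-exo-dig in the same flask.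
4. Forward: rings A and B are bought intact; the chain is trimmed to the alkyne; C8=C17 of ring B is epoxidised; the 6α-oxyl radical oxidises C18, the equatorial methyl of ring A that lies syn-pentane to O6; LiAlH4 frees the triol; carboalumination–iodination; the last step joins the chain and closes the butenolide.
5. Stereochemistry: C5, C6, C9, C10 from larixol; C8 from α-face epoxidation (β face shielded by axial C20) and hydride opening at C17; C4 from the intramolecular hydrogen abstraction; E C13=C14 from syn-carboalumination; Z C5′=C6′ from anti-oxymetalation.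

Key step: step 12

Assumption: (+)-larixol and (Z)-3-methylpent-2-en-4-yn-1-ol are taken as purchasable; the target SMILES is read as the 6α,8α,18-triol of the normal labdane series (5α-H, 9α-H, 10β-CH3, 4α-CH2OH, 8β-CH3).

**Route**

Step 1
Reactants: 1 (+)-larixol, (13S)-labda-8(17),14-diene-6α,13-diol
Product: 2 6α-hydroxy-14,15-dinorlabd-8(17)-en-13-one
Conditions: KMnO4, acetone/H2O, 0 °C
Reagents that add atoms: none
Why: Permanganate oxidative cleavage of a tertiary vinyl carbinol (dihydroxylation of the monosubstituted C14=C15 alkene, then glycol cleavage between C13 and C14) should excise C14 and C15 and leave the C13 methyl ketone, while the hindered 1,1-disubstituted C8=C17 alkene and the secondary C6 carbinol are expected to react more slowly, as is usual for labdane vinyl carbinols of the manool and sclareol type.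

Step 2
Reactants: 2 6α-hydroxy-14,15-dinorlabd-8(17)-en-13-one
Product: 3 6α-(triethylsilyloxy)-14,15-dinorlabd-8(17)-en-13-one
Conditions: Et3SiCl, imidazole, DMF, 20 °C
Reagents that add atoms: chlorotriethylsilane, CC[Si](Cl)(CC)CC
Why: Silyl ether formation on the only hydroxyl masks O6 against the amide base and the chlorophosphate of the next step, and no stereocentre is touched.

Step 3
Reactants: 3 6α-(triethylsilyloxy)-14,15-dinorlabd-8(17)-en-13-one
Product: 5 6α-(triethylsilyloxy)-15,16-dinorlabd-8(17)-en-13-yne, via enol phosphate 4 (not isolated)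
Conditions: LiN(i-Pr)2 (1.05 equiv), THF, −78 °C; ClP(O)(OEt)2, −78 → 20 °C; LiN(i-Pr)2 (2.3 equiv), −78 → 20 °C; aq. NH4Cl
Reagents that add atoms: none
Why: Kinetic deprotonation of the methyl group and O-phosphorylation should give the terminal enol phosphate, from which excess amide base eliminates diethyl phosphate (enol phosphate to alkyne elimination of methyl ketones), so that the former ketone methyl becomes the alkyne terminus, called C14 from here on.

Step 4
Reactants: 5 6α-(triethylsilyloxy)-15,16-dinorlabd-8(17)-en-13-yne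
Product: 6 15,16-dinorlabd-8(17)-en-13-yn-6α-ol
Conditions: Bu4NF, THF, 20 °C
Reagents that add atoms: none
Why: Fluoride-induced desilylation frees the 6α-hydroxyl that is needed as the radical anchor, and the terminal alkyne and the exocyclic alkene are inert to fluoride.

Step 5
Reactants: 6 15,16-dinorlabd-8(17)-en-13-yn-6α-ol
Product: 7 8α,17-epoxy-15,16-dinorlabd-13-yn-6α-ol
Conditions: mCPBA, CH2Cl2, 0 °C
Reagents that add atoms: 3-chloroperoxybenzoic acid, OOC(=O)c1cccc(Cl)c1
Why: Prilezhaev epoxidation of the electron-rich 1,1-disubstituted alkene (the terminal alkyne reacts far more slowly) should occur from the α face, because the β face of C8 is shielded by the syn-axial C20 methyl on C10 and by the C11 chain, which sets C8 with oxygen α (equatorial).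

Step 6
Reactants: 7 8α,17-epoxy-15,16-dinorlabd-13-yn-6α-ol
Product: 8 8α,17-epoxy-15,16-dinorlabd-13-yn-6α-yl nitrite
Conditions: NOCl, pyridine, −20 °C
Reagents that add atoms: nitrosyl chloride, O=NCl
Why: O-Nitrosation of the secondary alcohol gives the nitrite ester needed for the Barton reaction, and pyridine takes up the HCl so that the epoxide should survive.

Step 7
Reactants: 8 8α,17-epoxy-15,16-dinorlabd-13-yn-6α-yl nitrite
Product: 9 8α,17-epoxy-6α-hydroxy-15,16-dinorlabd-13-yn-18-yl nitrate
Conditions: hν (Hg lamp, Pyrex filter), O2, benzene, 15 °C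
Reagents that add atoms: dioxygen, O=O
Why: Barton nitrite photolysis in its oxygen-trapping variant: O–NO homolysis gives the 6α-oxyl radical, which abstracts hydrogen through a six-membered transition state from the only methyl within reach, the equatorial 4α-methyl C18 (syn-pentane array O6–C6–C5–C4–C18), and the C18 radical is trapped by O2 and then by NO as the nitrate, so that the two methyls on C4 are told apart and C4 becomes a stereocentre with CH2O on the α side.

Step 8
Reactants: 9 8α,17-epoxy-6α-hydroxy-15,16-dinorlabd-13-yn-18-yl nitrate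
Product: 10 15,16-dinorlabd-13-yne-6α,8α,18-triol
Conditions: LiAlH4, THF, 0 → 50 °C; H2O/NaOH work-up
Reagents that add atoms: none
Why: LiAlH4 should cleave the nitrate ester at the O–N bond to the primary alcohol and open the spiro-epoxide by SN2 hydride delivery to the unhindered C17 methylene, which leaves the α C8–O bond untouched and turns C17 into the 8β-methyl, while an isolated terminal alkyne is not reduced under these conditions.

Step 9
Reactants: 10 15,16-dinorlabd-13-yne-6α,8α,18-triol
Product: 12 (13E)-14-iodo-15-norlabd-13-ene-6α,8α,18-triol, via alkenylalane 11 (not isolated)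
Conditions: AlMe3 (7 equiv), Cp2ZrCl2 (0.3 equiv), CH2Cl2, 0 → 20 °C; then I2, THF, −30 → 0 °C
Reagents that add atoms: trimethylaluminium, C[Al](C)C; iodine, II
Why: Zirconium-catalysed carboalumination (Negishi carboalumination) adds CH3 and Al syn across the terminal alkyne with aluminium on the terminal carbon after the three hydroxyls have been tied up as dimethylaluminium alkoxides by the excess AlMe3, and iodinolysis of the C–Al bond with retention should give the E iodoalkene.

Step 10
Reactants: 13 (Z)-3-methylpent-2-en-4-yn-1-ol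
Product: 14 (Z)-3-methylpent-2-en-4-ynal
Conditions: MnO2, CH2Cl2, 20 °C, dark
Reagents that add atoms: none
Why: MnO2 oxidises the allylic alcohol selectively to the enal under neutral heterogeneous conditions, which should keep the Z geometry.

Step 11
Reactants: 14 (Z)-3-methylpent-2-en-4-ynal
Product: 15 (Z)-3-methylpent-2-en-4-ynoic acid
Conditions: NaClO2, NaH2PO4, 2-methylbut-2-ene, t-BuOH/H2O, 0 → 20 °C
Reagents that add atoms: sodium chlorite, [Na+].[O-]Cl=O
Why: Pinnick oxidation (chlorite with a hypochlorite scavenger) should convert the enal into the acid without touching the alkyne or isomerising the Z alkene.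

Step 12
Reactants: 12 (13E)-14-iodo-15-norlabd-13-ene-6α,8α,18-triol; 15 (Z)-3-methylpent-2-en-4-ynoic acid
Product: 17 (13E)-14-[(Z)-(3-methyl-5-oxofuran-2(5H)-ylidene)methyl]-15-norlabd-13-ene-6α,8α,18-triol, via dienynoic acid 16 (not isolated)
Conditions: Pd(PPh3)4 (5 mol %), CuI (10 mol %), Et3N, degassed MeCN, 20 °C, dark, slow addition of 15
Reagents that add atoms: none
Why: Oxidative addition of the C14–I bond of 12 to zerovalent palladium (with retention of the E geometry), transmetalation of the copper acetylide formed from the terminal alkyne of 15, and reductive elimination forge the C14–C6′ bond (Sonogashira coupling) and give seco acid 16. In 16 the Z C3′=C4′ bond holds the triethylammonium carboxylate beside the C5′≡C6′ triple bond, which is activated by π-coordination to divalent palladium or monovalent copper, so that the carboxylate oxygen adds anti and protonolysis of the alkenyl–metal bond releases the butenolide. The closest known reaction type is the palladium/copper-catalysed tandem alkynylation–lactonisation that turns (Z)-2-en-4-ynoic acids into (Z)-γ-alkylidenebutenolides. The single ring formed, the butenolide ring (bond O1′–C5′), closes in the 5-exo-dig mode. No stereocentre is created; the Z geometry of C5′=C6′ follows from the anti addition of O and H across the alkyne, and the E geometry of C13=C14 is carried over from 12. The step needs coupling before cyclisation, 5-exo over 6-endo closure (2-pyranone) and tolerance of three free hydroxyls; the fast copper-acetylide pathway of the terminal alkyne, the cis carboxylate whose reach favours the nearer alkyne carbon C5′, and the neutral amine medium are expected to secure these.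

**Compound list**

1 | (+)-larixol, (13S)-labda-8(17),14-diene-6α,13-diol | C=C[C@@](C)(O)CC[C@@H]1[C@@]2(C)CCCC(C)(C)[C@@H]2[C@@H](O)CC1=C | starting material
2 | 6α-hydroxy-14,15-dinorlabd-8(17)-en-13-one (methyl ketone) | CC(=O)CC[C@@H]1[C@@]2(C)CCCC(C)(C)[C@@H]2[C@@H](O)CC1=C | intermediate
3 | 6α-(triethylsilyloxy)-14,15-dinorlabd-8(17)-en-13-one | CC(=O)CC[C@@H]1[C@@]2(C)CCCC(C)(C)[C@@H]2[C@@H](O[Si](CC)(CC)CC)CC1=C | intermediate
4 | diethyl 6α-(triethylsilyloxy)-14,15-dinorlabda-8(17),13(16)-dien-13-yl phosphate (terminal enol phosphate) | C=C(OP(=O)(OCC)OCC)CC[C@@H]1[C@@]2(C)CCCC(C)(C)[C@@H]2[C@@H](O[Si](CC)(CC)CC)CC1=C | intermediate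
5 | 6α-(triethylsilyloxy)-15,16-dinorlabd-8(17)-en-13-yne (chain on C9: CH2CH2C≡CH) | C#CCC[C@@H]1[C@@]2(C)CCCC(C)(C)[C@@H]2[C@@H](O[Si](CC)(CC)CC)CC1=C | intermediate
6 | 15,16-dinorlabd-8(17)-en-13-yn-6α-ol | C#CCC[C@@H]1[C@@]2(C)CCCC(C)(C)[C@@H]2[C@@H](O)CC1=C | intermediate
7 | 8α,17-epoxy-15,16-dinorlabd-13-yn-6α-ol (epoxide O on the α face of C8) | C#CCC[C@@H]1[C@@]2(C)CCCC(C)(C)[C@@H]2[C@@H](O)C[C@@]1(C3)O3 | intermediate
8 | 8α,17-epoxy-15,16-dinorlabd-13-yn-6α-yl nitrite | C#CCC[C@@H]1[C@@]2(C)CCCC(C)(C)[C@@H]2[C@@H](ON=O)C[C@@]1(C3)O3 | intermediate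
9 | 8α,17-epoxy-6α-hydroxy-15,16-dinorlabd-13-yn-18-yl nitrate (4α-CH2ONO2, 4β-CH3) | C#CCC[C@@H]1[C@@]2(C)CCC[C@@](C)(CO[N+](=O)[O-])[C@@H]2[C@@H](O)C[C@@]1(C3)O3 | intermediate
10 | 15,16-dinorlabd-13-yne-6α,8α,18-triol | C#CCC[C@@H]1[C@@]2(C)CCC[C@@](C)(CO)[C@@H]2[C@@H](O)C[C@@]1(C)O | intermediate
11 | (13E)-14-(dimethylalumanyl)-15-norlabd-13-ene-6α,8α,18-triol as its tris(dimethylaluminium alkoxide) | C[Al](C)/C=C(\C)CC[C@@H]1[C@@]2(C)CCC[C@@](C)(CO[Al](C)C)[C@@H]2[C@@H](O[Al](C)C)C[C@@]1(C)O[Al](C)C | intermediate
12 | (13E)-14-iodo-15-norlabd-13-ene-6α,8α,18-triol (iodine trans to the C12 chain, cis to the new methyl C16) | I/C=C(\C)CC[C@@H]1[C@@]2(C)CCC[C@@](C)(CO)[C@@H]2[C@@H](O)C[C@@]1(C)O | intermediate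
13 | (Z)-3-methylpent-2-en-4-yn-1-ol (ethynyl cis to CH2OH) | C#C/C(C)=C\CO | starting material
14 | (Z)-3-methylpent-2-en-4-ynal | C#C/C(C)=C\C=O | intermediate
15 | (Z)-3-methylpent-2-en-4-ynoic acid | C#C/C(C)=C\C(=O)O | intermediate
16 | (13E)-14-[(3Z)-4-carboxy-3-methylbut-3-en-1-yn-1-yl]-15-norlabd-13-ene-6α,8α,18-triol (dienynoic seco acid) | OC(=O)\C=C(C)/C#C/C=C(\C)CC[C@@H]1[C@@]2(C)CCC[C@@](C)(CO)[C@@H]2[C@@H](O)C[C@@]1(C)O | intermediate
17 | (13E)-14-[(Z)-(3-methyl-5-oxofuran-2(5H)-ylidene)methyl]-15-norlabd-13-ene-6α,8α,18-triol (CNP0126806.1) | CC1=CC(=O)O/C1=C\C=C(/C)CC[C@@H]1[C@@]2(C)CCC[C@@](C)(CO)[C@@H]2[C@@H](O)C[C@@]1(C)O | target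

**Step count and risks**

Total steps: 12. Longest linear sequence: 10 (steps 1–9 and 12).

Steps most likely to fail:

1. Step 7. The 6α-oxyl radical may fragment (β-scission of C5–C6 or C6–C7) instead of abstracting hydrogen, and capture of the C18 radical by O2 may be incomplete, so that nitrate, nitroso and carbonyl products would form side by side. The fallback sets out from nitrite 8 and returns at triol 10. It uses the classical anaerobic Barton reaction with NO as the only trap: photolysis of 8 under argon should give the C18 nitroso compound F1, which tautomerises in warm 2-propanol to the 18-oxime F2. Reductive deoximation with TiCl3/NH4OAc in aqueous THF should give the 6α,18-lactol F3, the cyclic hemiacetal of the C18 aldehyde. LiAlH4 then reduces the lactol to the 6α,18-diol and opens the epoxide in the same operation, giving 10.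

2. Step 12. Acid 15 may cyclise to the methylene butenolide before it couples, seco acid 16 may close 6-endo to a 2-pyranone, and the alkyne may homocouple oxidatively. The fallback sets out from 15 and 12 and returns at 17; it separates coupling from ring closure. Acid 15 is esterified (Me3SiCHN2, MeOH/toluene) to methyl (Z)-3-methylpent-2-en-4-ynoate F4, which is coupled with 12 under Sonogashira conditions to the dienynoate F5. Saponification (LiOH, THF/H2O) gives acid 16, now isolated, and Ag2CO3-catalysed 5-exo-dig lactonisation of this (Z)-2-en-4-ynoic acid should deliver 17.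

3. Step 9. Carbometalation may stall on the aggregated tris(aluminium alkoxide), or the alkenylalane may be protonated before iodination. The fallback sets out from 10 and returns at 12; it runs the carbometalation on a masked substrate. Et3SiCl/imidazole silylates O6 and O18 (the tertiary O8 stays free) to the bis(silyl ether) F6. Carboalumination through the alkenylalane F7 and iodinolysis give the protected iodoalkene F8, and Bu4NF returns 12.

**Further compounds**

F1 | step 7 | 8α,17-epoxy-18-nitroso-15,16-dinorlabd-13-yn-6α-ol | C#CCC[C@@H]1[C@@]2(C)CCC[C@@](C)(CN=O)[C@@H]2[C@@H](O)C[C@@]1(C3)O3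
F2 | step 7 | 8α,17-epoxy-6α-hydroxy-15,16-dinorlabd-13-yn-18-al (E)-oxime | C#CCC[C@@H]1[C@@]2(C)CCC[C@@](C)(/C=N/O)[C@@H]2[C@@H](O)C[C@@]1(C3)O3
F3 | step 7 | 6α,18:8α,17-diepoxy-15,16-dinorlabd-13-yn-18-ol (lactol, C18 epimers) | C#CCC[C@@H]1[C@@]2(C)CCC[C@@](C)(C3O)[C@@H]2[C@@H](O3)C[C@@]1(C4)O4
F4 | step 12 | methyl (Z)-3-methylpent-2-en-4-ynoate | C#C/C(C)=C\C(=O)OC
F5 | step 12 | methyl ester of seco acid 16 | COC(=O)\C=C(C)/C#C/C=C(\C)CC[C@@H]1[C@@]2(C)CCC[C@@](C)(CO)[C@@H]2[C@@H](O)C[C@@]1(C)O
F6 | step 9 | 6α,18-bis(triethylsilyloxy)-15,16-dinorlabd-13-yn-8α-ol | C#CCC[C@@H]1[C@@]2(C)CCC[C@@](C)(CO[Si](CC)(CC)CC)[C@@H]2[C@@H](O[Si](CC)(CC)CC)C[C@@]1(C)O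
F7 | step 9 | (13E)-14-(dimethylalumanyl)-6α,18-bis(triethylsilyloxy)-15-norlabd-13-en-8α-ol as its dimethylaluminium alkoxide | C[Al](C)/C=C(\C)CC[C@@H]1[C@@]2(C)CCC[C@@](C)(CO[Si](CC)(CC)CC)[C@@H]2[C@@H](O[Si](CC)(CC)CC)C[C@@]1(C)O[Al](C)C
F8 | step 9 | (13E)-14-iodo-6α,18-bis(triethylsilyloxy)-15-norlabd-13-en-8α-ol | I/C=C(\C)CC[C@@H]1[C@@]2(C)CCC[C@@](C)(CO[Si](CC)(CC)CC)[C@@H]2[C@@H](O[Si](CC)(CC)CC)C[C@@]1(C)O
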